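## Retrosynthetic overview
1. Glabrol (**5**) comes from a double aromatic Claisen [3,3] rearrangement of the bis(1,1-dimethylallyl) ether **4**. The tertiary allyl unit puts a normal prenyl group (not a reverse prenyl) on C-8 and C-3′.
2. Ether **4** comes from Lindlar semi-hydrogenation of the bis(1,1-dimethylpropargyl) ether **3**. Ether **3** comes from Cu-catalysed O-alkylation of (2S)-liquiritigenin (**1**) with 3-chloro-3-methylbut-1-yne (**2**).
3. No ring is built. The chromanone ring and the C-2 stereocentre are carried intact from purchased natural (2S)-liquiritigenin, which is the only chirality source.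

**Assumptions:** (2S)-liquiritigenin is the natural licorice flavanone and is commercially available. The target SMILES is (2S) by CIP (O > aryl > CH2 > H), the same as liquiritigenin. In the thermal Claisen of the 7-O-ether, C-8 is favoured over C-6, and any 6-prenyl isomer is removed by chromatography.

## Route

**Step 1**
Reactants: **1** (2S)-liquiritigenin; **2** 3-chloro-3-methylbut-1-yne
Product: **3** (2S)-7,4′-bis(2-methylbut-3-yn-2-yloxy)flavanone
Conditions: **2** (4 equiv), K2CO3, KI, CuI (cat.), MeCN, 40 °C
Reagents that add atoms: 3-chloro-3-methylbut-1-yne, CC(C)(Cl)C#C
Why: Cu(I) converts the tertiary propargylic chloride into a copper-allenylidene-type electrophile that is attacked by the phenoxide at the tertiary carbon (Cu-catalysed Williamson-type propargylation). Mild K2CO3 at low temperature limits retro-oxa-Michael ring opening, so C-2 is untouched.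

**Step 2**
Reactants: **3**
Product: **4** (2S)-7,4′-bis(2-methylbut-3-en-2-yloxy)flavanone
Conditions: H2 (1 atm), Lindlar catalyst (Pd/CaCO3, Pb-poisoned), quinoline, EtOAc, rt; stop at full consumption of the alkynes
Reagents that add atoms: none (only H2 is added)
Why: Lindlar semi-hydrogenation stops at the alkene stage, and terminal alkynes give terminal vinyl groups, so no new stereocentre or alkene geometry arises. The aryl ketone and the aryl ethers are not reduced.

**Step 3**
Reactants: **4**
Product: **5** Glabrol, (2S)-7,4′-dihydroxy-8,3′-bis(3-methylbut-2-enyl)flavanone
Conditions: PhCl, 140 °C, sealed tube, N2, 12–24 h; then silica chromatography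
Reagents that add atoms: none
Why: Each aryl 1,1-dimethylallyl ether undergoes an ortho aromatic Claisen [3,3] rearrangement through a chair transition state. The new C–C bond forms at the terminal CH2 of the vinyl group, giving Ar–CH2–CH=CMe2 (normal prenyl). The dienone then tautomerises to the free phenol. The 4′-ether has two equivalent ortho positions, so it gives the 3′-prenyl product, and the 7-ether rearranges mainly to C-8. The C-2 centre is not involved, so its configuration is retained.

## Checks
- **Structure:** the flavanone core (chroman-4-one, 2-aryl), 7-OH, 8-prenyl, 4′-OH and 3′-prenyl all match the target SMILES. Formula of **4** and **5** is C25H28O4; Claisen is an isomerisation, so every atom is accounted for.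
- **Functional groups:** the ketone, the ring ether and the phenols survive all three steps. The prenyl alkenes are only formed in step 3, after the hydrogenation.
- **Stereochemistry:** C-2 is set by purchased **1**. The stereocentre is written as [C@@H] with the same neighbour order in every SMILES below, which is (S) throughout.

## Compound list
1 | (2S)-liquiritigenin, (2S)-7,4′-dihydroxyflavanone | Oc1ccc([C@@H]2CC(=O)c3ccc(O)cc3O2)cc1 | starting material
2 | 3-chloro-3-methylbut-1-yne | CC(C)(Cl)C#C | starting material
3 | (2S)-7,4′-bis(2-methylbut-3-yn-2-yloxy)flavanone | CC(C)(C#C)Oc1ccc([C@@H]2CC(=O)c3ccc(OC(C)(C)C#C)cc3O2)cc1 | intermediate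
4 | (2S)-7,4′-bis(2-methylbut-3-en-2-yloxy)flavanone | C=CC(C)(C)Oc1ccc([C@@H]2CC(=O)c3ccc(OC(C)(C)C=C)cc3O2)cc1 | intermediate
5 | Glabrol | CC(C)=CCc1cc([C@@H]2CC(=O)c3ccc(O)c(CC=C(C)C)c3O2)ccc1O | target

## Totals
Total steps: 3. Longest linear sequence: 3.

## Three steps most likely to fail
1. **Step 1 (bis-tertiary etherification):** the yield may be low, or the flavanone may partly racemise through ring opening to the chalcone under K2CO3.
   - Fallback: drop base-mediated alkylation and make the tertiary allyl aryl ethers under Lewis-acid, non-basic conditions from 2-methylbut-3-en-2-yl trichloroacetimidate with cat. BF3·OEt2. This also removes the Lindlar step.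
2. **Step 2 (Lindlar):** Pd can ionise tertiary allylic or propargylic aryl ethers (hydrogenolysis), and over-reduction to the saturated ether is possible.
   - Fallback: a non-Pd alkyne reduction, either hydroboration with Cy2BH then AcOH protodeboronation, or Zn(Cu/Ag) in MeOH/H2O.
3. **Step 3 (double Claisen):** risks are C-6 versus C-8 regioselectivity, thermal racemisation or ionisation of the tertiary ether, and cyclisation of the new prenyl group onto the adjacent phenol.
   - Fallback: make the ordinary 7,4′-bis(3-methylbut-2-enyl) ethers and promote ortho-prenylation with BCl3 in CH2Cl2 at −78 to 0 °C. This avoids high temperature, but the regioselectivity must be checked.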